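**Retrosynthetic overview**

- The plan rests on one feature: each of the three isovaleryl C=O groups sits between two oxygen-bearing ring carbons (OMe and OH on rings A and C, two OH on ring B). The four hydroxyls ortho to the ketones are therefore exactly the positions a ketone oxygen can reach through a five-membered metallacycle.
- Target ⇒ its triacetate (methanolysis of three aryl acetates) ⇒ the triacetate of the tetra-deoxy trimer, by forming these four aryl C–O bonds last in one ketone-directed C–H hydroxylation.
- Tetra-deoxy trimer ⇒ two ArCH2–Ar bonds by Friedel–Crafts benzylation of two equivalents of the ring A/C phenol with 2,6-bis(hydroxymethyl)-4-isovalerylphenol (ring B).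
- Ring A/C phenol from 2-methylresorcinol (C-acylation, 4-O-benzylation, 2-O-methylation, debenzylation); ring B from phenol (para-acylation, double hydroxymethylation).
- No ring is formed at any stage: all three benzene rings are bought, and the target has no stereocentre.

Key step: step 9

Remark: rings A and C are the two identical O-methylated terminal rings and ring B is the central ring; the target is achiral, so no configuration has to be set.

**Route**

Step 1
Reactants: 1 2-methylresorcinol; 2 isovaleryl chloride (3-methylbutanoyl chloride)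
Product: 3 1-(2,4-dihydroxy-3-methylphenyl)-3-methylbutan-1-one
Conditions: AlCl3 (3 equiv), PhNO2, 0 °C → 60 °C; then aq. HCl
Reagents that add atoms: none
Why: Friedel–Crafts acylation; the two ring positions ortho/para to the hydroxyls are equivalent by symmetry, so a single mono-ketone should form, and it is deactivated towards a second acylation.

Step 2
Reactants: 3 1-(2,4-dihydroxy-3-methylphenyl)-3-methylbutan-1-one
Product: 4 1-[4-(benzyloxy)-2-hydroxy-3-methylphenyl]-3-methylbutan-1-one
Conditions: BnBr (1.05 equiv), K2CO3, acetone, reflux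
Reagents that add atoms: benzyl bromide, BrCc1ccccc1
Why: Williamson etherification; the 2-OH is hydrogen-bonded to the ketone and is the poorer nucleophile, so one equivalent of benzyl bromide should alkylate only the 4-OH.

Step 3
Reactants: 4 1-[4-(benzyloxy)-2-hydroxy-3-methylphenyl]-3-methylbutan-1-one
Product: 5 1-[4-(benzyloxy)-2-methoxy-3-methylphenyl]-3-methylbutan-1-one
Conditions: MeI (excess), K2CO3, DMF, 60 °C
Reagents that add atoms: iodomethane, CI
Why: Williamson O-methylation of the remaining chelated phenol, driven by the polar solvent and excess iodomethane; carbonate does not deprotonate the ketone alpha-CH2, so C-methylation is not expected.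

Step 4
Reactants: 5 1-[4-(benzyloxy)-2-methoxy-3-methylphenyl]-3-methylbutan-1-one
Product: 6 1-(4-hydroxy-2-methoxy-3-methylphenyl)-3-methylbutan-1-one
Conditions: H2 (1 atm), 10% Pd/C, EtOAc, rt
Reagents that add atoms: none
Why: Hydrogenolysis of the benzyl aryl ether over palladium on carbon; in neutral ethyl acetate at 1 atm it should be much faster than reduction of the aryl ketone, and the uptake is stopped after one equivalent of hydrogen.

Step 5
Reactants: 7 phenol; 2 isovaleryl chloride
Product: 9 1-(4-hydroxyphenyl)-3-methylbutan-1-one, via phenyl 3-methylbutanoate 8 (not isolated)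
Conditions: CH2Cl2, 0 °C → rt; then AlCl3 (2 equiv), PhNO2, rt → 50 °C; aq. HCl
Reagents that add atoms: none
Why: O-acylation followed by AlCl3-mediated Fries rearrangement, which at low temperature in nitrobenzene favours the para-hydroxy ketone.

Step 6
Reactants: 9 1-(4-hydroxyphenyl)-3-methylbutan-1-one
Product: 10 1-[4-hydroxy-3,5-bis(hydroxymethyl)phenyl]-3-methylbutan-1-one
Conditions: 37% aq. CH2O (6 equiv), NaOH (1.0 equiv), H2O/MeOH, 40 °C; then AcOH, 0 °C
Reagents that add atoms: formaldehyde, C=O
Why: Lederer–Manasse hydroxymethylation at the two free ortho positions of the phenoxide (para is blocked by the acyl group); with one equivalent of NaOH the only base present is the weakly basic acylphenoxide, which should keep aldol hydroxymethylation at the ketone alpha-carbon slow.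

Step 7
Reactants: 10 1-[4-hydroxy-3,5-bis(hydroxymethyl)phenyl]-3-methylbutan-1-one; 6 1-(4-hydroxy-2-methoxy-3-methylphenyl)-3-methylbutan-1-one (4 equiv, excess recovered)
Product: 11 2,6-bis[2-hydroxy-4-methoxy-3-methyl-5-(3-methylbutanoyl)benzyl]-4-(3-methylbutanoyl)phenol (tetra-deoxy trimer)
Conditions: p-TsOH·H2O (20 mol%), 1,4-dioxane, 90 °C
Reagents that add atoms: none
Why: Acid-catalysed Friedel–Crafts benzylation through the protonated ortho-quinone methide of 10, at C5 of 6, the only position of 6 that is ortho to the hydroxyl and para to the methoxy group; 10 has no activated free ring position and cannot oligomerise through carbon, and the excess of 6 suppresses dibenzyl ether formation.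

Step 8
Reactants: 11 tetra-deoxy trimer (triphenol)
Product: 12 2,6-bis[2-acetoxy-4-methoxy-3-methyl-5-(3-methylbutanoyl)benzyl]-4-(3-methylbutanoyl)phenyl acetate (tetra-deoxy trimer triacetate)
Conditions: Ac2O, pyridine, DMAP (cat.), CH2Cl2, rt
Reagents that add atoms: acetic anhydride, CC(=O)OC(C)=O
Why: DMAP-catalysed acetylation of all three phenols, which masks them as electron-withdrawing esters and makes the rings harder to oxidise in the next step.

Step 9
Reactants: 12 tetra-deoxy trimer triacetate
Product: 14 2,6-bis[2-acetoxy-6-hydroxy-4-methoxy-3-methyl-5-(3-methylbutanoyl)benzyl]-3,5-dihydroxy-4-(3-methylbutanoyl)phenyl acetate (target triacetate), via aryl tetrakis(trifluoroacetate) 13 (not isolated)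
Conditions: [RuCl2(p-cymene)]2 (10 mol%), PhI(OCOCF3)2 (6 equiv, in portions), CF3CO2H/(CF3CO)2O 3:1, 80 °C; then evaporation, MeCN/H2O, rt
Reagents that add atoms: [bis(trifluoroacetoxy)iodo]benzene, O=C(OI(OC(=O)C(F)(F)F)c1ccccc1)C(F)(F)F; trifluoroacetic acid (solvent, exchanges trifluoroacetate with oxidant and metal), OC(=O)C(F)(F)F
Why: Proposed new method: in trifluoroacetic acid the chloride-bridged dimer should give a divalent ruthenium trifluoroacetate that binds a ketone oxygen and cleaves the neighbouring aryl C–H bond by carboxylate-assisted concerted metalation-deprotonation to a five-membered ruthenacycle; PhI(OCOCF3)2 oxidises this to tetravalent ruthenium, and C–O reductive elimination releases an aryl trifluoroacetate and divalent ruthenium, the cycle running four times (once on ring A, once on ring C, twice on ring B). The closest known reaction type is the ketone-directed ortho C–H hydroxylation of simple aryl ketones with this catalyst and oxidant, established for one unhindered site per molecule, whereas here each C–H bond lies between the acyl-bearing carbon and a carbon carrying a benzylic CH2, and ring B must react a second time after it has become an electron-poor aryl trifluoroacetate. No ring is closed and no stereocentre is formed. Site selectivity is built into 12, because its only four aromatic C–H bonds are the four ortho to the ketones (the other ortho carbon of rings A and C carries OMe), and each ketone can turn its oxygen towards the C–H side. Chemoselectivity over the two ArCH2Ar bridges, the ketone alpha-CH2 groups and one-electron oxidation of the anisole rings is sought from the acetates and ketones, which lower the electron density of all three rings, and from the anhydride, which keeps every new phenol masked as its trifluoroacetate until the neutral aqueous work-up, which should cleave these labile esters and leave the acetates.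

Step 10
Reactants: 14 target triacetate
Product: 15 1-[3,5-bis[[2,6-dihydroxy-4-methoxy-3-methyl-5-(3-methylbutanoyl)phenyl]methyl]-2,4,6-trihydroxyphenyl]-3-methylbutan-1-one (CNP0158539.0)
Conditions: K2CO3 (6 equiv), degassed MeOH, Ar, 0 °C → rt; then 1 M HCl
Reagents that add atoms: none
Why: Base-mediated methanolysis (transesterification) of the three aryl acetates; ketones, the aryl methyl ethers and the methylene bridges should be inert at this temperature, and exclusion of oxygen protects the phenoxides of the electron-rich product.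

**Compound list**

1 | 2-methylresorcinol (2-methylbenzene-1,3-diol) | Cc1c(O)cccc1O | starting material
2 | isovaleryl chloride (3-methylbutanoyl chloride) | CC(C)CC(Cl)=O | starting material
3 | 1-(2,4-dihydroxy-3-methylphenyl)-3-methylbutan-1-one | CC(C)CC(=O)c1ccc(O)c(C)c1O | intermediate
4 | 1-[4-(benzyloxy)-2-hydroxy-3-methylphenyl]-3-methylbutan-1-one | CC(C)CC(=O)c1ccc(OCc2ccccc2)c(C)c1O | intermediate
5 | 1-[4-(benzyloxy)-2-methoxy-3-methylphenyl]-3-methylbutan-1-one | COc1c(C)c(OCc2ccccc2)ccc1C(=O)CC(C)C | intermediate
6 | 1-(4-hydroxy-2-methoxy-3-methylphenyl)-3-methylbutan-1-one | COc1c(C)c(O)ccc1C(=O)CC(C)C | intermediate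
7 | phenol | Oc1ccccc1 | starting material
8 | phenyl 3-methylbutanoate (not isolated) | CC(C)CC(=O)Oc1ccccc1 | intermediate
9 | 1-(4-hydroxyphenyl)-3-methylbutan-1-one | CC(C)CC(=O)c1ccc(O)cc1 | intermediate
10 | 1-[4-hydroxy-3,5-bis(hydroxymethyl)phenyl]-3-methylbutan-1-one | CC(C)CC(=O)c1cc(CO)c(O)c(CO)c1 | intermediate
11 | 2,6-bis[2-hydroxy-4-methoxy-3-methyl-5-(3-methylbutanoyl)benzyl]-4-(3-methylbutanoyl)phenol | COc1c(C)c(O)c(Cc2cc(C(=O)CC(C)C)cc(Cc3cc(C(=O)CC(C)C)c(OC)c(C)c3O)c2O)cc1C(=O)CC(C)C | intermediate
12 | 2,6-bis[2-acetoxy-4-methoxy-3-methyl-5-(3-methylbutanoyl)benzyl]-4-(3-methylbutanoyl)phenyl acetate | COc1c(C)c(OC(C)=O)c(Cc2cc(C(=O)CC(C)C)cc(Cc3cc(C(=O)CC(C)C)c(OC)c(C)c3OC(C)=O)c2OC(C)=O)cc1C(=O)CC(C)C | intermediate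
13 | tetrakis(trifluoroacetate) of 14 at the four new phenolic oxygens (not isolated) | COc1c(C)c(OC(C)=O)c(Cc2c(OC(=O)C(F)(F)F)c(C(=O)CC(C)C)c(OC(=O)C(F)(F)F)c(Cc3c(OC(=O)C(F)(F)F)c(C(=O)CC(C)C)c(OC)c(C)c3OC(C)=O)c2OC(C)=O)c(OC(=O)C(F)(F)F)c1C(=O)CC(C)C | intermediate
14 | 2,6-bis[2-acetoxy-6-hydroxy-4-methoxy-3-methyl-5-(3-methylbutanoyl)benzyl]-3,5-dihydroxy-4-(3-methylbutanoyl)phenyl acetate | COc1c(C)c(OC(C)=O)c(Cc2c(O)c(C(=O)CC(C)C)c(O)c(Cc3c(O)c(C(=O)CC(C)C)c(OC)c(C)c3OC(C)=O)c2OC(C)=O)c(O)c1C(=O)CC(C)C | intermediate
15 | 1-[3,5-bis[[2,6-dihydroxy-4-methoxy-3-methyl-5-(3-methylbutanoyl)phenyl]methyl]-2,4,6-trihydroxyphenyl]-3-methylbutan-1-one (CNP0158539.0) | COc1c(C)c(O)c(Cc2c(O)c(Cc3c(O)c(C)c(OC)c(C(=O)CC(C)C)c3O)c(O)c(C(=O)CC(C)C)c2O)c(O)c1C(=O)CC(C)C | target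

**Step count**

Total: 10 steps. Longest linear sequence: 8 steps (steps 1–4 and 7–10, from 2-methylresorcinol); the ring B branch contributes steps 5 and 6.

**Steps most likely to fail**

1. Step 9 (proposed new method). Ruthenation at C–H bonds that are flanked on both sides may be slow. The hypervalent iodine reagent could then oxidise the benzylic bridges or the ketone alpha-positions instead, or the sequence could stall after two or three C–O bonds, most likely at the second hydroxylation of ring B.
Fallback with known chemistry, setting out from 6 and 2 and coming back to the route at 15: the ortho oxygens are moved into the building blocks and the methylene bridges are made last. Acetylation of 6 (Ac2O, pyridine) would give 3-methoxy-2-methyl-4-(3-methylbutanoyl)phenyl acetate F1. Its single ortho C–H bond has only a hydrogen as its other neighbour, so the known one-site ketone-directed hydroxylation ([RuCl2(p-cymene)]2, PhI(OCOCF3)2, CF3CO2H/(CF3CO)2O) applies. It should give 5-acetoxy-3-methoxy-4-methyl-2-(3-methylbutanoyl)phenyl trifluoroacetate F2 in the flask and, after aqueous work-up, 5-hydroxy-3-methoxy-2-methyl-4-(3-methylbutanoyl)phenyl acetate F3. Methanolysis (K2CO3, MeOH) would give 1-(4,6-dihydroxy-2-methoxy-3-methylphenyl)-3-methylbutan-1-one F4. A phenol Mannich reaction (aq. CH2O, Me2NH, EtOH) at its only free ring position would give 1-[3-[(dimethylamino)methyl]-2,4-dihydroxy-6-methoxy-5-methylphenyl]-3-methylbutan-1-one F5. Ring B is taken from commercial phloroglucinol, acylated with 2 (AlCl3, PhNO2) to 3-methyl-1-(2,4,6-trihydroxyphenyl)butan-1-one F6. Heating F6 with two equivalents of F5 in dioxane should give 15 directly, by ortho-quinone methide formation with loss of Me2NH and C-alkylation of the phloroglucinol at its two free positions. F5 has no free ring position and cannot condense with itself.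

2. Step 7. Ionisation of the acyl-deactivated benzylic alcohols may be slow, so that dibenzyl ether formation or incomplete second benzylation competes with C-alkylation.
Fallback, setting out from 6 and 10 and coming back at 12: the two ArCH2–Ar bonds are made by Suzuki–Miyaura coupling, with the site fixed by a halogen instead of by ring electronics. Iodination of 6 (N-iodosuccinimide, cat. TsOH, MeCN) ortho to the hydroxyl would give 1-(4-hydroxy-5-iodo-2-methoxy-3-methylphenyl)-3-methylbutan-1-one F7. Acetylation would give 6-iodo-3-methoxy-2-methyl-4-(3-methylbutanoyl)phenyl acetate F8. Miyaura borylation (bis(pinacolato)diboron, PdCl2(dppf), KOAc, dioxane, 80 °C) would give 3-methoxy-2-methyl-4-(3-methylbutanoyl)-6-(4,4,5,5-tetramethyl-1,3,2-dioxaborolan-2-yl)phenyl acetate F9. In parallel, 10 with HBr in AcOH would give 1-[3,5-bis(bromomethyl)-4-hydroxyphenyl]-3-methylbutan-1-one F10. Acid-catalysed acetylation (Ac2O, cat. H2SO4) would give 2,6-bis(bromomethyl)-4-(3-methylbutanoyl)phenyl acetate F11. Coupling of F11 with F9 (2.2 equiv; PdCl2(dppf), CsF, dioxane, 80 °C) should give 12; any acetate lost on the way is put back with Ac2O/pyridine before isolation.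

3. Step 6. The second hydroxymethylation of the deactivated phenoxide may be sluggish, and aldol addition of formaldehyde at the ketone alpha-carbon or condensation of the benzylic alcohols may take over on prolonged heating.
Fallback, setting out from 9 and coming back at 10: the two carbons are introduced at the aldehyde oxidation level. Duff diformylation of 9 (hexamethylenetetramine, CF3CO2H, reflux; then aq. HCl) would give 2-hydroxy-5-(3-methylbutanoyl)benzene-1,3-dicarbaldehyde F12. Chemoselective reduction of the two aldehydes in the presence of the aryl ketone with NaBH(OAc)3 should then give 10.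

**Further compounds**

F1 | step 9 | 3-methoxy-2-methyl-4-(3-methylbutanoyl)phenyl acetate | COc1c(C)c(OC(C)=O)ccc1C(=O)CC(C)C
F2 | step 9 | 5-acetoxy-3-methoxy-4-methyl-2-(3-methylbutanoyl)phenyl trifluoroacetate | COc1c(C)c(OC(C)=O)cc(OC(=O)C(F)(F)F)c1C(=O)CC(C)C
F3 | step 9 | 5-hydroxy-3-methoxy-2-methyl-4-(3-methylbutanoyl)phenyl acetate | COc1c(C)c(OC(C)=O)cc(O)c1C(=O)CC(C)C
F4 | step 9 | 1-(4,6-dihydroxy-2-methoxy-3-methylphenyl)-3-methylbutan-1-one | COc1c(C)c(O)cc(O)c1C(=O)CC(C)C
F5 | step 9 | 1-[3-[(dimethylamino)methyl]-2,4-dihydroxy-6-methoxy-5-methylphenyl]-3-methylbutan-1-one | COc1c(C)c(O)c(CN(C)C)c(O)c1C(=O)CC(C)C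
F6 | step 9 | 3-methyl-1-(2,4,6-trihydroxyphenyl)butan-1-one | CC(C)CC(=O)c1c(O)cc(O)cc1O
F7 | step 7 | 1-(4-hydroxy-5-iodo-2-methoxy-3-methylphenyl)-3-methylbutan-1-one | COc1c(C)c(O)c(I)cc1C(=O)CC(C)C
F8 | step 7 | 6-iodo-3-methoxy-2-methyl-4-(3-methylbutanoyl)phenyl acetate | COc1c(C)c(OC(C)=O)c(I)cc1C(=O)CC(C)C
F9 | step 7 | 3-methoxy-2-methyl-4-(3-methylbutanoyl)-6-(4,4,5,5-tetramethyl-1,3,2-dioxaborolan-2-yl)phenyl acetate | COc1c(C)c(OC(C)=O)c(B2OC(C)(C)C(C)(C)O2)cc1C(=O)CC(C)C
F10 | step 7 | 1-[3,5-bis(bromomethyl)-4-hydroxyphenyl]-3-methylbutan-1-one | CC(C)CC(=O)c1cc(CBr)c(O)c(CBr)c1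
F11 | step 7 | 2,6-bis(bromomethyl)-4-(3-methylbutanoyl)phenyl acetate | CC(C)CC(=O)c1cc(CBr)c(OC(C)=O)c(CBr)c1
F12 | step 6 | 2-hydroxy-5-(3-methylbutanoyl)benzene-1,3-dicarbaldehyde | CC(C)CC(=O)c1cc(C=O)c(O)c(C=O)c1
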